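**Retrosynthetic overview**
1. The last step closes the ten-membered carbocycle and the α-methylene lactone together: C6–C7 by intramolecular chromium allylation of a Z-enal with a 2-(bromomethyl)enoate, then lactone C–O closure.
2. The 2-(bromomethyl)enoate comes from a C7 aldehyde and methyl propiolate (vinylalumination, then SN2′ bromination). The C8 isobutyrate is a C–O bond made with inversion (Mitsunobu) on a D-ribo carbinol.
3. Key bond: the furanone O–C3 bond, formed by 5-endo-dig addition of the C10 tertiary hydroxyl to a C2≡C3 ynone. The ynone comes from a lithium acetylide and a γ-lactone (C1–C2 bond) in the same flask.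
4. Building blocks: 2-C-methyl-D-ribono-1,4-lactone (1; gives C1, C7–C10, C14 and the 9R,10R centres) and (Z)-3-methylpent-2-en-4-yn-1-ol (2; gives C2–C6, C15 and the 4Z alkene).
5. Ring order: furanone first (step 3), then carbocycle and lactone together (step 10).

Assumption: the target is read from the SMILES as 4Z,6R,7S,8S,9R,10R; all compounds carry germacranolide atom numbers (C1–C15), and 1 and 2 are bought.

**Step 1**
Reactants: 1 2-C-methyl-D-ribono-1,4-lactone
Product: 3 3,5-di-O-triethylsilyl-2-C-methyl-D-ribono-1,4-lactone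
Conditions: TESCl (2.2 equiv), imidazole, DMF, 0 → 23 °C
Reagents that add atoms: chlorotriethylsilane, CC[Si](Cl)(CC)CC
Why: Silyl ether formation is selective for the primary and secondary hydroxyls because the tertiary hydroxyl next to the lactone carbonyl is too hindered to react at this temperature; no stereocentre is touched.

**Step 2**
Reactants: 2 (Z)-3-methylpent-2-en-4-yn-1-ol
Product: 4 (Z)-tert-butyldimethyl[(3-methylpent-2-en-4-yn-1-yl)oxy]silane
Conditions: TBSCl, imidazole, CH2Cl2, 0 → 23 °C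
Reagents that add atoms: tert-butylchlorodimethylsilane, CC(C)(C)[Si](C)(C)Cl
Why: Standard silyl ether formation that leaves the terminal alkyne and the Z alkene untouched.

**Step 3**
Reactants: 3 3,5-di-O-triethylsilyl-2-C-methyl-D-ribono-1,4-lactone; 4 (Z)-tert-butyldimethyl[(3-methylpent-2-en-4-yn-1-yl)oxy]silane
Product: 7 (2R)-5-[(2Z)-4-(tert-butyldimethylsilyloxy)but-2-en-2-yl]-2-[(1R,2R)-2-hydroxy-1,3-bis(triethylsilyloxy)propyl]-2-methylfuran-3(2H)-one, via lithium acetylide 5 (not isolated), via hydroxy ynone 6 (not isolated)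
Conditions: 4 (2.3 equiv), n-BuLi (2.2 equiv), THF, −78 °C; add 3, −78 → −40 °C; AcOH, −78 °C; aqueous wash, crude into toluene; (Ph3P)AuNTf2 (2 mol %), 23 °C
Reagents that add atoms: none
Why: Proposed new method: the acetylide opens the α-hydroxy lactone to the ring–chain pair lactol/α′-hydroxy ynone 6, and a cationic monovalent gold catalyst π-activates the alkyne of either tautomer so that the C10 tertiary hydroxyl adds 5-endo-dig at C3 and protodeauration (with hemiketal collapse when the lactol reacts) funnels both forms to the 3(2H)-furanone while freeing the C8 carbinol; the closest known reaction type is the gold-catalysed cycloisomerisation of isolated γ-hydroxy alkynones to 3(2H)-furanones, here extended to a lactol-masked ynone made in the same flask; C10 keeps its oxygen and configuration.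

**Step 4**
Reactants: 7 (2R)-5-[(2Z)-4-(tert-butyldimethylsilyloxy)but-2-en-2-yl]-2-[(1R,2R)-2-hydroxy-1,3-bis(triethylsilyloxy)propyl]-2-methylfuran-3(2H)-one
Product: 8 (2S,3R)-3-{(2R)-5-[(2Z)-4-(tert-butyldimethylsilyloxy)but-2-en-2-yl]-2-methyl-3-oxo-2,3-dihydrofuran-2-yl}-1,3-bis(triethylsilyloxy)propan-2-yl 2-methylpropanoate
Conditions: i-PrCO2H, PPh3, DIAD, toluene, 0 → 45 °C
Reagents that add atoms: isobutyric acid, CC(C)C(=O)O
Why: Mitsunobu esterification, in which isobutyrate displaces the C8 alkoxyphosphonium by SN2, inverts C8 from the D-ribo to the required L-lyxo configuration (8S) and installs the ester in the same operation; the C8 carbinol is the only free hydroxyl.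

**Step 5**
Reactants: 8 (2S,3R)-3-{(2R)-5-[(2Z)-4-(tert-butyldimethylsilyloxy)but-2-en-2-yl]-2-methyl-3-oxo-2,3-dihydrofuran-2-yl}-1,3-bis(triethylsilyloxy)propan-2-yl 2-methylpropanoate
Product: 9 (2R,3R)-3-{(2R)-5-[(2Z)-4-(tert-butyldimethylsilyloxy)but-2-en-2-yl]-2-methyl-3-oxo-2,3-dihydrofuran-2-yl}-1-oxo-3-(triethylsilyloxy)propan-2-yl 2-methylpropanoate
Conditions: (COCl)2, DMSO, CH2Cl2, −78 → −35 °C; Et3N, −78 → −20 °C
Reagents that add atoms: none
Why: Swern oxidation run directly on the silyl ether, where the chlorosulfonium salt cleaves only the unhindered primary TES ether (the secondary TES and primary TBS ethers stay) and the alkoxysulfonium collapses to the C7 aldehyde, the cold amine step sparing the C8 centre (its descriptor changes to R only through priorities).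

**Step 6**
Reactants: 9 (2R,3R)-3-{(2R)-5-[(2Z)-4-(tert-butyldimethylsilyloxy)but-2-en-2-yl]-2-methyl-3-oxo-2,3-dihydrofuran-2-yl}-1-oxo-3-(triethylsilyloxy)propan-2-yl 2-methylpropanoate
Product: 10 methyl (4S,5R)-5-{(2R)-5-[(2Z)-4-(tert-butyldimethylsilyloxy)but-2-en-2-yl]-2-methyl-3-oxo-2,3-dihydrofuran-2-yl}-3-hydroxy-2-methylidene-4-(2-methylpropanoyloxy)-5-(triethylsilyloxy)pentanoate (both C3 epimers)
Conditions: i-Bu2AlH, NMO, THF, 0 °C; methyl propiolate, 0 °C; then 9, 0 → 23 °C; Rochelle salt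
Reagents that add atoms: methyl propiolate, C#CC(=O)OC
Why: Vinylalumination, an amine-free Morita–Baylis–Hillman equivalent, in which hydroalumination of the propiolate gives the α-aluminated acrylate that adds to the aldehyde without base, so the α-acyloxy centre C8 is not epimerised; the new C7 carbinol forms as a mixture that step 7 erases.

**Step 7**
Reactants: 10 methyl (4S,5R)-5-{(2R)-5-[(2Z)-4-(tert-butyldimethylsilyloxy)but-2-en-2-yl]-2-methyl-3-oxo-2,3-dihydrofuran-2-yl}-3-hydroxy-2-methylidene-4-(2-methylpropanoyloxy)-5-(triethylsilyloxy)pentanoate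
Product: 11 methyl (2Z,4S,5R)-2-(bromomethyl)-5-{(2R)-5-[(2Z)-4-(tert-butyldimethylsilyloxy)but-2-en-2-yl]-2-methyl-3-oxo-2,3-dihydrofuran-2-yl}-4-(2-methylpropanoyloxy)-5-(triethylsilyloxy)pent-2-enoate
Conditions: NBS, Me2S, CH2Cl2, −20 → 0 °C
Reagents that add atoms: N-bromosuccinimide, BrN1C(=O)CCC1=O
Why: Corey–Kim-type activation with allylic transposition (SN2′), in which bromide attacks the terminal methylene of the alkoxysulfonium and gives the conjugated, thermodynamically preferred Z trisubstituted allyl bromide, removing the C7 stereocentre.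

**Step 8**
Reactants: 11 methyl (2Z,4S,5R)-2-(bromomethyl)-5-{(2R)-5-[(2Z)-4-(tert-butyldimethylsilyloxy)but-2-en-2-yl]-2-methyl-3-oxo-2,3-dihydrofuran-2-yl}-4-(2-methylpropanoyloxy)-5-(triethylsilyloxy)pent-2-enoate
Product: 12 methyl (2Z,4S,5R)-2-(bromomethyl)-5-hydroxy-5-{(2R)-5-[(2Z)-4-hydroxybut-2-en-2-yl]-2-methyl-3-oxo-2,3-dihydrofuran-2-yl}-4-(2-methylpropanoyloxy)pent-2-enoate
Conditions: aq. HF (48%), MeCN, 0 °C
Reagents that add atoms: none
Why: Fluoride-driven desilylation under acidic, amine-free conditions frees the C6 allylic alcohol and the C9 hydroxyl, with no nucleophile present for the allyl bromide and acyl migration slow at low pH.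

**Step 9**
Reactants: 12 methyl (2Z,4S,5R)-2-(bromomethyl)-5-hydroxy-5-{(2R)-5-[(2Z)-4-hydroxybut-2-en-2-yl]-2-methyl-3-oxo-2,3-dihydrofuran-2-yl}-4-(2-methylpropanoyloxy)pent-2-enoate
Product: 13 methyl (2Z,4S,5R)-2-(bromomethyl)-5-hydroxy-5-{(2R)-2-methyl-3-oxo-5-[(2Z)-4-oxobut-2-en-2-yl]-2,3-dihydrofuran-2-yl}-4-(2-methylpropanoyloxy)pent-2-enoate
Conditions: MnO2 (20 equiv), CH2Cl2, 23 °C, dark; used at once
Reagents that add atoms: none
Why: Allylic oxidation with MnO2 converts only the primary allylic alcohol to the enal, leaves the non-allylic C9 alcohol and keeps the Z geometry.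

**Step 10**
Reactants: 13 methyl (2Z,4S,5R)-2-(bromomethyl)-5-hydroxy-5-{(2R)-2-methyl-3-oxo-5-[(2Z)-4-oxobut-2-en-2-yl]-2,3-dihydrofuran-2-yl}-4-(2-methylpropanoyloxy)pent-2-enoate
Product: 15 (4Z,6R,7S,8S,9R,10R)-9-hydroxy-8-(2-methylpropanoyloxy)-1-oxo-3,10-epoxygermacra-2,4,11(13)-trien-12,6-olide (CNP0265772.1), via hydroxy ester 14 (not isolated)
Conditions: CrCl2 (10 equiv), THF–DMF 10:1, 23 °C, slow addition of 13 to 3 mM; aq. NH4Cl
Reagents that add atoms: none
Why: Intramolecular Nozaki–Hiyama-type (Barbier) allylation, in which the allylchromium adds through C7 to the C6 aldehyde via a chair-like six-membered transition state that gives the anti adduct (6,7-trans), the C8 stereocentre (H-8 eclipsing the allyl unit to avoid allylic strain) is expected to direct attack to the face giving 6R,7S, and the chromium alkoxide then closes the lactone on the methyl ester.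

**Compound list**
1 | 2-C-methyl-D-ribono-1,4-lactone, (3R,4R,5R)-3,4-dihydroxy-5-(hydroxymethyl)-3-methyloxolan-2-one | O=C1[C@](C)(O)[C@H](O)[C@@H](CO)O1 | starting material
2 | (Z)-3-methylpent-2-en-4-yn-1-ol | C#C/C(C)=C\CO | starting material
3 | (3R,4R,5R)-3-hydroxy-3-methyl-4-(triethylsilyloxy)-5-[(triethylsilyloxy)methyl]oxolan-2-one | O=C1[C@](C)(O)[C@H](O[Si](CC)(CC)CC)[C@@H](CO[Si](CC)(CC)CC)O1 | intermediate
4 | (Z)-tert-butyldimethyl[(3-methylpent-2-en-4-yn-1-yl)oxy]silane | C#C/C(C)=C\CO[Si](C)(C)C(C)(C)C | intermediate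
5 | lithium acetylide of 4 | [Li]C#C/C(C)=C\CO[Si](C)(C)C(C)(C)C | intermediate
6 | (2Z,7R,8R,9R)-1-(tert-butyldimethylsilyloxy)-7,9-dihydroxy-3,7-dimethyl-8,10-bis(triethylsilyloxy)dec-2-en-4-yn-6-one (in equilibrium with its five-membered lactol) | CC(C)(C)[Si](C)(C)OC/C=C(/C)C#CC(=O)[C@](C)(O)[C@H](O[Si](CC)(CC)CC)[C@H](O)CO[Si](CC)(CC)CC | intermediate
7 | (2R)-5-[(2Z)-4-(tert-butyldimethylsilyloxy)but-2-en-2-yl]-2-[(1R,2R)-2-hydroxy-1,3-bis(triethylsilyloxy)propyl]-2-methylfuran-3(2H)-one | CC(C)(C)[Si](C)(C)OC/C=C(/C)C1=CC(=O)[C@](C)(O1)[C@H](O[Si](CC)(CC)CC)[C@H](O)CO[Si](CC)(CC)CC | intermediate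
8 | (2S,3R)-3-{(2R)-5-[(2Z)-4-(tert-butyldimethylsilyloxy)but-2-en-2-yl]-2-methyl-3-oxo-2,3-dihydrofuran-2-yl}-1,3-bis(triethylsilyloxy)propan-2-yl 2-methylpropanoate | CC(C)(C)[Si](C)(C)OC/C=C(/C)C1=CC(=O)[C@](C)(O1)[C@H](O[Si](CC)(CC)CC)[C@@H](OC(=O)C(C)C)CO[Si](CC)(CC)CC | intermediate
9 | (2R,3R)-3-{(2R)-5-[(2Z)-4-(tert-butyldimethylsilyloxy)but-2-en-2-yl]-2-methyl-3-oxo-2,3-dihydrofuran-2-yl}-1-oxo-3-(triethylsilyloxy)propan-2-yl 2-methylpropanoate | CC(C)(C)[Si](C)(C)OC/C=C(/C)C1=CC(=O)[C@](C)(O1)[C@H](O[Si](CC)(CC)CC)[C@@H](OC(=O)C(C)C)C=O | intermediate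
10 | methyl (4S,5R)-5-{(2R)-5-[(2Z)-4-(tert-butyldimethylsilyloxy)but-2-en-2-yl]-2-methyl-3-oxo-2,3-dihydrofuran-2-yl}-3-hydroxy-2-methylidene-4-(2-methylpropanoyloxy)-5-(triethylsilyloxy)pentanoate, both C3 epimers | CC(C)(C)[Si](C)(C)OC/C=C(/C)C1=CC(=O)[C@](C)(O1)[C@H](O[Si](CC)(CC)CC)[C@@H](OC(=O)C(C)C)C(O)C(=C)C(=O)OC | intermediate
11 | methyl (2Z,4S,5R)-2-(bromomethyl)-5-{(2R)-5-[(2Z)-4-(tert-butyldimethylsilyloxy)but-2-en-2-yl]-2-methyl-3-oxo-2,3-dihydrofuran-2-yl}-4-(2-methylpropanoyloxy)-5-(triethylsilyloxy)pent-2-enoate | CC(C)(C)[Si](C)(C)OC/C=C(/C)C1=CC(=O)[C@](C)(O1)[C@H](O[Si](CC)(CC)CC)[C@@H](OC(=O)C(C)C)/C=C(\CBr)C(=O)OC | intermediate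
12 | methyl (2Z,4S,5R)-2-(bromomethyl)-5-hydroxy-5-{(2R)-5-[(2Z)-4-hydroxybut-2-en-2-yl]-2-methyl-3-oxo-2,3-dihydrofuran-2-yl}-4-(2-methylpropanoyloxy)pent-2-enoate | OC/C=C(/C)C1=CC(=O)[C@](C)(O1)[C@H](O)[C@@H](OC(=O)C(C)C)/C=C(\CBr)C(=O)OC | intermediate
13 | methyl (2Z,4S,5R)-2-(bromomethyl)-5-hydroxy-5-{(2R)-2-methyl-3-oxo-5-[(2Z)-4-oxobut-2-en-2-yl]-2,3-dihydrofuran-2-yl}-4-(2-methylpropanoyloxy)pent-2-enoate | O=C/C=C(/C)C1=CC(=O)[C@](C)(O1)[C@H](O)[C@@H](OC(=O)C(C)C)/C=C(\CBr)C(=O)OC | intermediate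
14 | methyl 2-[(4Z,6R,7S,8S,9R,10R)-6,9-dihydroxy-8-(2-methylpropanoyloxy)-1-oxo-3,10-epoxygermacra-2,4-dien-7-yl]prop-2-enoate | C=C(C(=O)OC)[C@H]1[C@H](O)/C=C(/C)C2=CC(=O)[C@](C)(O2)[C@H](O)[C@H]1OC(=O)C(C)C | intermediate
15 | (4Z,6R,7S,8S,9R,10R)-9-hydroxy-8-(2-methylpropanoyloxy)-1-oxo-3,10-epoxygermacra-2,4,11(13)-trien-12,6-olide | C=C1C(=O)O[C@@H]2/C=C(/C)C3=CC(=O)[C@](C)(O3)[C@H](O)[C@@H](OC(=O)C(C)C)[C@@H]12 | target

**Step count and risks**
Total steps: 10. Longest linear sequence: 9 (steps 1, 3, 4, 5, 6, 7, 8, 9, 10 from 1).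

Steps most likely to fail:

- Step 3 (the proposed new step). The crude lactol may cyclise slowly, or silyl groups may shift at the alkoxide stage. The fallback uses known chemistry and sets out from 3 with acetylide 5. The addition is run as above and hydroxy ynone 6 is isolated by chromatography. Et2NH in EtOH adds to the ynone to give the β-diethylamino enone F1. Aqueous AcOH in THF then lets the C10 hydroxyl displace the amine by addition–elimination, which gives 7, where the route is rejoined.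

- Step 4. The carbinol is hindered, isobutyric acid is a weak Mitsunobu acid, and the furanone carbonyl could take part and give retention or elimination. The fallback sets out from 3. LiOH in THF/H2O followed by buffering to pH 4 gives the hydroxy acid F2. PPh3 and DIAD close the lactone by carboxylate attack at C8 with inversion (Mitsunobu lactonisation) to the L-lyxo lactone F3. F3 is taken through the step 3 conditions with 5 to the C8-epimeric furanone alcohol F4. Acylation with (i-PrCO)2O and DMAP, with retention, gives 8, where the route is rejoined.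

- Step 10. The facial selectivity relative to C8 is not secured by precedent on this exact ring, and oligomerisation competes. The fallback sets out from 12. Hexabutylditin with Pd(PPh3)4 (zerovalent palladium) in THF gives the allylstannane diol F5. MnO2 gives the stannyl enal F6. BF3·OEt2 in CH2Cl2 at −78 °C and 2 mM closes the ring by a Lewis-acid-promoted SE2′ addition through an open transition state, which has a different facial and syn/anti preference from the chromium chelate. This gives 14, which lactonises with PPTS to 15.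

**Further compounds**
F1 | step 3 | (E)-β-diethylamino enone from 6: (2Z,4E,7R,8R,9R)-1-(tert-butyldimethylsilyloxy)-4-(diethylamino)-7,9-dihydroxy-3,7-dimethyl-8,10-bis(triethylsilyloxy)deca-2,4-dien-6-one | CC(C)(C)[Si](C)(C)OC/C=C(/C)\C(N(CC)CC)=C/C(=O)[C@](C)(O)[C@H](O[Si](CC)(CC)CC)[C@H](O)CO[Si](CC)(CC)CC
F2 | step 4 | (2R,3R,4R)-2,4-dihydroxy-2-methyl-3,5-bis(triethylsilyloxy)pentanoic acid | OC(=O)[C@](C)(O)[C@H](O[Si](CC)(CC)CC)[C@H](O)CO[Si](CC)(CC)CC
F3 | step 4 | 3,5-di-O-triethylsilyl-2-C-methyl-L-lyxono-1,4-lactone, (3R,4R,5S) | O=C1[C@](C)(O)[C@H](O[Si](CC)(CC)CC)[C@H](CO[Si](CC)(CC)CC)O1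
F4 | step 4 | (2R)-5-[(2Z)-4-(tert-butyldimethylsilyloxy)but-2-en-2-yl]-2-[(1R,2S)-2-hydroxy-1,3-bis(triethylsilyloxy)propyl]-2-methylfuran-3(2H)-one | CC(C)(C)[Si](C)(C)OC/C=C(/C)C1=CC(=O)[C@](C)(O1)[C@H](O[Si](CC)(CC)CC)[C@@H](O)CO[Si](CC)(CC)CC
F5 | step 10 | methyl (2Z,4S,5R)-5-hydroxy-5-{(2R)-5-[(2Z)-4-hydroxybut-2-en-2-yl]-2-methyl-3-oxo-2,3-dihydrofuran-2-yl}-4-(2-methylpropanoyloxy)-2-[(tributylstannyl)methyl]pent-2-enoate | OC/C=C(/C)C1=CC(=O)[C@](C)(O1)[C@H](O)[C@@H](OC(=O)C(C)C)/C=C(\C[Sn](CCCC)(CCCC)CCCC)C(=O)OC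
F6 | step 10 | methyl (2Z,4S,5R)-5-hydroxy-5-{(2R)-2-methyl-3-oxo-5-[(2Z)-4-oxobut-2-en-2-yl]-2,3-dihydrofuran-2-yl}-4-(2-methylpropanoyloxy)-2-[(tributylstannyl)methyl]pent-2-enoate | O=C/C=C(/C)C1=CC(=O)[C@](C)(O1)[C@H](O)[C@@H](OC(=O)C(C)C)/C=C(\C[Sn](CCCC)(CCCC)CCCC)C(=O)OC
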